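**Retrosynthetic overview** (labels: C7/C8/C9 = ArCH(O)/CH/CH2O of the 4-hydroxyphenyl half; primed labels = 4-methoxyphenyl half)
1. 23 ⇐ 20: the tetrahydrofuran is closed last, forming the C7–O bond by 5-exo addition of the C9' hydroxyl to a para-quinone methide.
2. 20 ⇐ 18 ⇐ 15 + 16: reduction and acetylation of an all-trans γ-lactone; C7–C8 bond by lactone aldol addition.
3. 15 ⇐ 11 + 12: C7'–aryl bond by Grignard addition, lactone closure (the only temporary ring, formed first), acid equilibration to the trans lactone.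
4. 11 ⇐ 9 ⇐ 5 + 6: C8–C8' bond by Johnson–Claisen [3,3] rearrangement with 1,3-chirality transfer, then ozonolysis.
5. 5 ⇐ 1: (R)-but-3-yn-2-ol, hydroxymethylation/silylation and cis-semihydrogenation.

Assumption: (R)-but-3-yn-2-ol (catalogue compound, made in bulk by lipase resolution) is bought enantiopure and is the only chiral input; the route is a paper design and has not been run.

**Step 1**
Reactants: 1 (R)-but-3-yn-2-ol
Product: 4 (R)-5-[(tert-butyldiphenylsilyl)oxy]pent-3-yn-2-ol, via lithium (R)-4-lithiobut-3-yn-2-olate 2 (not isolated), via dilithium (R)-pent-2-yne-1,4-diolate 3 (not isolated)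
Conditions: n-BuLi (2.05 equiv), THF, −78 to 0 °C; (CH2O)n, −78 °C to rt; then t-BuPh2SiCl (1.0 equiv), 0 °C to rt; H2O
Reagents that add atoms: formaldehyde (from paraformaldehyde), C=O; tert-butyl(chloro)diphenylsilane, CC(C)(C)[Si](Cl)(c1ccccc1)c1ccccc1
Why: Double deprotonation gives the alkoxide–acetylide whose carbon end adds to formaldehyde (acetylide 1,2-addition), and the bulky silyl chloride then caps only the primary alkoxide (chemoselective silylation); the carbinol stereocentre is not touched.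

**Step 2**
Reactants: 4 (R)-5-[(tert-butyldiphenylsilyl)oxy]pent-3-yn-2-ol
Product: 5 (2R,3Z)-5-[(tert-butyldiphenylsilyl)oxy]pent-3-en-2-ol
Conditions: H2 (1 atm), Pd/CaCO3 poisoned with Pb(OAc)2, quinoline, EtOAc, rt
Reagents that add atoms: none
Why: Lindlar semihydrogenation adds H2 syn to the alkyne and stops at the (Z)-alkene; the (R) centre is untouched.

**Step 3**
Reactants: 5 (2R,3Z)-5-[(tert-butyldiphenylsilyl)oxy]pent-3-en-2-ol; 6 triethyl orthoacetate
Product: 9 ethyl (3S,4E)-3-{[(tert-butyldiphenylsilyl)oxy]methyl}hex-4-enoate, via mixed orthoester 7 (not isolated), via ketene acetal 8 (not isolated)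
Conditions: MeC(OEt)3 (6 equiv), EtCO2H (5 mol%), 135 °C, EtOH distilled off
Reagents that add atoms: none
Why: Johnson–Claisen [3,3]-sigmatropic rearrangement: orthoester exchange and loss of ethanol give ketene acetal 8, which rearranges suprafacially through a chair transition state with the methyl group equatorial (the cis CH2OSi group blocks the axial alternative), forming the C8–C8' bond and relaying the (R) carbinol chirality into the new (3S) centre while the old centre becomes a trans alkene.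

**Step 4**
Reactants: 9 ethyl (3S,4E)-3-{[(tert-butyldiphenylsilyl)oxy]methyl}hex-4-enoate
Product: 11 ethyl (3R)-4-[(tert-butyldiphenylsilyl)oxy]-3-formylbutanoate, via ozonide 10 (not isolated)
Conditions: O3, CH2Cl2, −78 °C; then PPh3, −78 °C to rt; used crude at once
Reagents that add atoms: ozone, [O-][O+]=O
Why: Ozonolysis with reductive work-up cleaves the propenyl group to the C7' aldehyde without touching the adjacent stereocentre, which is kept cold to avoid enolization.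

**Step 5**
Reactants: 11 ethyl (3R)-4-[(tert-butyldiphenylsilyl)oxy]-3-formylbutanoate; 12 4-methoxyphenylmagnesium bromide
Product: 14 (4R,5RS)-4-{[(tert-butyldiphenylsilyl)oxy]methyl}-5-(4-methoxyphenyl)dihydrofuran-2(3H)-one (cis/trans mixture), via bromomagnesium alkoxide 13 (not isolated)
Conditions: 4-MeOC6H4MgBr (1.05 equiv), THF, −78 °C, then 0 °C to rt; H2O
Reagents that add atoms: none
Why: Chemoselective Grignard 1,2-addition to the aldehyde (faster than to the ester at −78 °C) gives alkoxide 13, which closes the γ-lactone by transesterification on warming; the new benzylic centre forms unselectively and is corrected in step 6.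

**Step 6**
Reactants: 14 (4R,5RS)-lactone mixture
Product: 15 (4R,5S)-4-{[(tert-butyldiphenylsilyl)oxy]methyl}-5-(4-methoxyphenyl)dihydrofuran-2(3H)-one (trans)
Conditions: CF3CO2H (10 vol%), CH2Cl2, 0 °C to rt
Reagents that add atoms: none
Why: Reversible SN1 ionization of the 4-methoxybenzylic C–O bond and relactonization (acid-mediated thermodynamic epimerization) funnels both epimers to the more stable 4,5-trans lactone, so C7' (5S) is set by the C8' centre; the silyl ether tolerates the acid.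

**Step 7**
Reactants: 15 (4R,5S)-lactone; 16 4-[(tert-butyldimethylsilyl)oxy]benzaldehyde
Product: 18 (3R,4R,5S)-3-[(RS)-{4-[(tert-butyldimethylsilyl)oxy]phenyl}(hydroxy)methyl]-4-{[(tert-butyldiphenylsilyl)oxy]methyl}-5-(4-methoxyphenyl)dihydrofuran-2(3H)-one, via lithium enolate 17 (not isolated)
Conditions: LiN(SiMe3)2 (1.1 equiv), THF, −78 °C; 16 (1.2 equiv), −78 °C; AcOH quench
Reagents that add atoms: none
Why: Lactone enolate aldol addition in which the aldehyde approaches the enolate face opposite the C4 substituent, giving the 3,4-trans (3R) product; the carbinol centre forms as a mixture that is erased in step 10.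

**Step 8**
Reactants: 18 aldol adduct
Product: 19 (1S,2R,3S,4RS)-4-{4-[(tert-butyldimethylsilyl)oxy]phenyl}-2-{[(tert-butyldiphenylsilyl)oxy]methyl}-3-(hydroxymethyl)-1-(4-methoxyphenyl)butane-1,4-diol
Conditions: LiBH4 (3 equiv), THF, 0 °C to rt; aq. work-up
Reagents that add atoms: none
Why: Hydride reduction of the lactone opens it to the primary C9 alcohol and the C7' benzylic alcohol without breaking any bond to a stereocentre; both silyl ethers survive.

**Step 9**
Reactants: 19 triol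
Product: 20 (1S,2R,3S,4RS)-3-(acetoxymethyl)-4-{4-[(tert-butyldimethylsilyl)oxy]phenyl}-2-{[(tert-butyldiphenylsilyl)oxy]methyl}-1-(4-methoxyphenyl)butane-1,4-diyl diacetate
Conditions: Ac2O, pyridine, DMAP (cat.), CH2Cl2, 0 °C to rt
Reagents that add atoms: acetic anhydride, CC(=O)OC(C)=O
Why: DMAP-catalysed acetylation esterifies all three free hydroxyls, installing the two acetates of the target and a benzylic acetate leaving group at C7.

**Step 10**
Reactants: 20 triacetate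
Product: 23 [(2R,3S,4R)-4-[(S)-acetoxy(4-methoxyphenyl)methyl]-2-(4-hydroxyphenyl)tetrahydrofuran-3-yl]methyl acetate (target), via phenol alcohol 21 (not isolated), via para-quinone methide 22 (not isolated)
Conditions: Bu4NF (2.5 equiv), AcOH (2.5 equiv), THF, 0 °C to rt; then Et3N (3 equiv), rt
Reagents that add atoms: none
Why: Buffered fluoride desilylation frees the phenol and the C9' alcohol, base then triggers 1,6-elimination of acetate to para-quinone methide 22, and 5-exo oxa-Michael (1,6-conjugate) addition of the C9' hydroxyl closes the tetrahydrofuran with the aryl group trans to the C8 substituent (2R), both C7 epimers converging through the planar intermediate; the 4-methoxybenzylic acetate cannot form a quinone methide and stays.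

**Compound list**
1 | (R)-but-3-yn-2-ol | C[C@@H](O)C#C | starting material
2 | lithium (R)-4-lithiobut-3-yn-2-olate | C[C@@H](O[Li])C#C[Li] | intermediate
3 | dilithium (R)-pent-2-yne-1,4-diolate | C[C@@H](O[Li])C#CCO[Li] | intermediate
4 | (R)-5-[(tert-butyldiphenylsilyl)oxy]pent-3-yn-2-ol | C[C@@H](O)C#CCO[Si](c1ccccc1)(c1ccccc1)C(C)(C)C | intermediate
5 | (2R,3Z)-5-[(tert-butyldiphenylsilyl)oxy]pent-3-en-2-ol | C[C@@H](O)/C=C\CO[Si](c1ccccc1)(c1ccccc1)C(C)(C)C | intermediate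
6 | triethyl orthoacetate (1,1,1-triethoxyethane) | CC(OCC)(OCC)OCC | starting material
7 | mixed orthoester, (2R,3Z)-5-[(tert-butyldiphenylsilyl)oxy]pent-3-en-2-yl diethyl orthoacetate | CCOC(C)(OCC)O[C@H](C)/C=C\CO[Si](c1ccccc1)(c1ccccc1)C(C)(C)C | intermediate
8 | ketene acetal, tert-butyl{[(2Z,4R)-4-[(1-ethoxyethenyl)oxy]pent-2-en-1-yl]oxy}diphenylsilane | C=C(OCC)O[C@H](C)/C=C\CO[Si](c1ccccc1)(c1ccccc1)C(C)(C)C | intermediate
9 | ethyl (3S,4E)-3-{[(tert-butyldiphenylsilyl)oxy]methyl}hex-4-enoate | CCOC(=O)C[C@H](CO[Si](c1ccccc1)(c1ccccc1)C(C)(C)C)/C=C/C | intermediate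
10 | ozonide, ethyl (3R)-4-[(tert-butyldiphenylsilyl)oxy]-3-(5-methyl-1,2,4-trioxolan-3-yl)butanoate | CCOC(=O)C[C@H](CO[Si](c1ccccc1)(c1ccccc1)C(C)(C)C)C1OOC(C)O1 | intermediate
11 | ethyl (3R)-4-[(tert-butyldiphenylsilyl)oxy]-3-formylbutanoate | CCOC(=O)C[C@H](CO[Si](c1ccccc1)(c1ccccc1)C(C)(C)C)C=O | intermediate
12 | 4-methoxyphenylmagnesium bromide | COc1ccc([Mg]Br)cc1 | starting material
13 | bromomagnesium (1RS,2R)-2-{[(tert-butyldiphenylsilyl)oxy]methyl}-4-ethoxy-1-(4-methoxyphenyl)-4-oxobutan-1-olate | CCOC(=O)C[C@H](CO[Si](c1ccccc1)(c1ccccc1)C(C)(C)C)C(O[Mg]Br)c1ccc(OC)cc1 | intermediate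
14 | (4R,5RS)-4-{[(tert-butyldiphenylsilyl)oxy]methyl}-5-(4-methoxyphenyl)dihydrofuran-2(3H)-one | COc1ccc(cc1)C1OC(=O)C[C@@H]1CO[Si](c1ccccc1)(c1ccccc1)C(C)(C)C | intermediate
15 | (4R,5S)-4-{[(tert-butyldiphenylsilyl)oxy]methyl}-5-(4-methoxyphenyl)dihydrofuran-2(3H)-one | COc1ccc(cc1)[C@H]1OC(=O)C[C@@H]1CO[Si](c1ccccc1)(c1ccccc1)C(C)(C)C | intermediate
16 | 4-[(tert-butyldimethylsilyl)oxy]benzaldehyde | O=Cc1ccc(O[Si](C)(C)C(C)(C)C)cc1 | starting material
17 | lithium (4R,5S)-4-{[(tert-butyldiphenylsilyl)oxy]methyl}-5-(4-methoxyphenyl)-4,5-dihydrofuran-2-olate | COc1ccc(cc1)[C@H]1OC(O[Li])=C[C@@H]1CO[Si](c1ccccc1)(c1ccccc1)C(C)(C)C | intermediate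
18 | (3R,4R,5S)-3-[(RS)-{4-[(tert-butyldimethylsilyl)oxy]phenyl}(hydroxy)methyl]-4-{[(tert-butyldiphenylsilyl)oxy]methyl}-5-(4-methoxyphenyl)dihydrofuran-2(3H)-one | COc1ccc(cc1)[C@H]1OC(=O)[C@@H](C(O)c2ccc(O[Si](C)(C)C(C)(C)C)cc2)[C@@H]1CO[Si](c1ccccc1)(c1ccccc1)C(C)(C)C | intermediate
19 | (1S,2R,3S,4RS)-4-{4-[(tert-butyldimethylsilyl)oxy]phenyl}-2-{[(tert-butyldiphenylsilyl)oxy]methyl}-3-(hydroxymethyl)-1-(4-methoxyphenyl)butane-1,4-diol | COc1ccc(cc1)[C@@H](O)[C@@H](CO[Si](c1ccccc1)(c1ccccc1)C(C)(C)C)[C@@H](CO)C(O)c1ccc(O[Si](C)(C)C(C)(C)C)cc1 | intermediate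
20 | (1S,2R,3S,4RS)-3-(acetoxymethyl)-4-{4-[(tert-butyldimethylsilyl)oxy]phenyl}-2-{[(tert-butyldiphenylsilyl)oxy]methyl}-1-(4-methoxyphenyl)butane-1,4-diyl diacetate | COc1ccc(cc1)[C@@H](OC(C)=O)[C@@H](CO[Si](c1ccccc1)(c1ccccc1)C(C)(C)C)[C@@H](COC(C)=O)C(OC(C)=O)c1ccc(O[Si](C)(C)C(C)(C)C)cc1 | intermediate
21 | (1S,2R,3S,4RS)-3-(acetoxymethyl)-2-(hydroxymethyl)-4-(4-hydroxyphenyl)-1-(4-methoxyphenyl)butane-1,4-diyl diacetate | COc1ccc(cc1)[C@@H](OC(C)=O)[C@@H](CO)[C@@H](COC(C)=O)C(OC(C)=O)c1ccc(O)cc1 | intermediate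
22 | (1S,2R,3S)-3-(acetoxymethyl)-2-(hydroxymethyl)-1-(4-methoxyphenyl)-4-(4-oxocyclohexa-2,5-dien-1-ylidene)butyl acetate (para-quinone methide) | COc1ccc(cc1)[C@@H](OC(C)=O)[C@@H](CO)[C@@H](COC(C)=O)C=C1C=CC(=O)C=C1 | intermediate
23 | [(2R,3S,4R)-4-[(S)-acetoxy(4-methoxyphenyl)methyl]-2-(4-hydroxyphenyl)tetrahydrofuran-3-yl]methyl acetate | COc1ccc([C@@H](OC(C)=O)[C@H]2CO[C@@H](c3ccc(O)cc3)[C@@H]2COC(C)=O)cc1 | target

**Totals**
Total step count: 10. Longest linear sequence: 10 steps (1 to 23); compounds 6, 12 and 16 are bought.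

**Steps most likely to fail, with fallbacks**

Step 10 (desilylation/quinone methide cyclization). The quinone methide may form before the C9' hydroxyl is free and be lost to water or oligomers, or the acetates may migrate. The fallback sets out from 18 and comes back at 23, closing the ring by acid instead of by base. The aldol hydroxyl of 18 is silylated (Et3SiOTf, 2,6-lutidine, CH2Cl2, −78 °C) to (3R,4R,5S)-3-[(RS)-{4-[(tert-butyldimethylsilyl)oxy]phenyl}(triethylsilyloxy)methyl]-4-{[(tert-butyldiphenylsilyl)oxy]methyl}-5-(4-methoxyphenyl)dihydrofuran-2(3H)-one F5. LiBH4 reduction gives (1S,2R,3S,4RS)-4-{4-[(tert-butyldimethylsilyl)oxy]phenyl}-2-{[(tert-butyldiphenylsilyl)oxy]methyl}-3-(hydroxymethyl)-1-(4-methoxyphenyl)-4-[(triethylsilyl)oxy]butan-1-ol F6. Acetylation gives (1S,2R,3S,4RS)-3-(acetoxymethyl)-4-{4-[(tert-butyldimethylsilyl)oxy]phenyl}-2-{[(tert-butyldiphenylsilyl)oxy]methyl}-1-(4-methoxyphenyl)-4-[(triethylsilyl)oxy]butyl acetate F7. Bu4NF/AcOH removes all three silyl groups to give (1S,2R,3S,4RS)-3-(acetoxymethyl)-4-hydroxy-2-(hydroxymethyl)-4-(4-hydroxyphenyl)-1-(4-methoxyphenyl)butyl acetate F8. Catalytic camphorsulfonic acid in CH2Cl2 then ionizes only the 4-hydroxybenzylic alcohol, and the primary hydroxyl closes the tetrahydrofuran to 23.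

Step 6 (cis to trans equilibration). Ionization may give elimination or an unfavourable ratio. The fallback sets out from 14 and comes back at 15, using SN2 inversion instead of equilibration. The isomers of 14 are separated; the cis isomer is opened with LiOH (THF/H2O, 0 °C, careful acidification) to (3R,4R)-3-{[(tert-butyldiphenylsilyl)oxy]methyl}-4-hydroxy-4-(4-methoxyphenyl)butanoic acid F4. Mitsunobu lactonization (PPh3, diisopropyl azodicarboxylate, THF, 0 °C) then closes it with inversion at the carbinol to 15.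

Step 5 (Grignard addition to the enolizable aldehyde next to an ester). The risks are epimerization of 11 or attack on the ester. The fallback sets out from 11 and comes back at 14, using acylation then reduction instead of aldehyde addition. Pinnick oxidation (NaClO2, NaH2PO4, 2-methylbut-2-ene, t-BuOH/H2O) gives (2R)-2-{[(tert-butyldiphenylsilyl)oxy]methyl}-4-ethoxy-4-oxobutanoic acid F1. Coupling with MeNHOMe·HCl (EDC·HCl, DMAP, CH2Cl2) gives ethyl (3R)-4-[(tert-butyldiphenylsilyl)oxy]-3-[methoxy(methyl)carbamoyl]butanoate F2. Reagent 12 adds once (THF, −40 °C) to give ethyl (3R)-3-{[(tert-butyldiphenylsilyl)oxy]methyl}-4-(4-methoxyphenyl)-4-oxobutanoate F3. NaBH4 in MeOH at −20 °C reduces the ketone and the hydroxy ester lactonizes to 14.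

**Further compounds**
F1 | step 5 | (2R)-2-{[(tert-butyldiphenylsilyl)oxy]methyl}-4-ethoxy-4-oxobutanoic acid | CCOC(=O)C[C@H](CO[Si](c1ccccc1)(c1ccccc1)C(C)(C)C)C(=O)O
F2 | step 5 | ethyl (3R)-4-[(tert-butyldiphenylsilyl)oxy]-3-[methoxy(methyl)carbamoyl]butanoate | CCOC(=O)C[C@H](CO[Si](c1ccccc1)(c1ccccc1)C(C)(C)C)C(=O)N(C)OC
F3 | step 5 | ethyl (3R)-3-{[(tert-butyldiphenylsilyl)oxy]methyl}-4-(4-methoxyphenyl)-4-oxobutanoate | CCOC(=O)C[C@H](CO[Si](c1ccccc1)(c1ccccc1)C(C)(C)C)C(=O)c1ccc(OC)cc1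
F4 | step 6 | (3R,4R)-3-{[(tert-butyldiphenylsilyl)oxy]methyl}-4-hydroxy-4-(4-methoxyphenyl)butanoic acid | COc1ccc(cc1)[C@H](O)[C@@H](CO[Si](c1ccccc1)(c1ccccc1)C(C)(C)C)CC(=O)O
F5 | step 10 | (3R,4R,5S)-3-[(RS)-{4-[(tert-butyldimethylsilyl)oxy]phenyl}(triethylsilyloxy)methyl]-4-{[(tert-butyldiphenylsilyl)oxy]methyl}-5-(4-methoxyphenyl)dihydrofuran-2(3H)-one | COc1ccc(cc1)[C@H]1OC(=O)[C@@H](C(O[Si](CC)(CC)CC)c2ccc(O[Si](C)(C)C(C)(C)C)cc2)[C@@H]1CO[Si](c1ccccc1)(c1ccccc1)C(C)(C)C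
F6 | step 10 | (1S,2R,3S,4RS)-4-{4-[(tert-butyldimethylsilyl)oxy]phenyl}-2-{[(tert-butyldiphenylsilyl)oxy]methyl}-3-(hydroxymethyl)-1-(4-methoxyphenyl)-4-[(triethylsilyl)oxy]butan-1-ol | COc1ccc(cc1)[C@@H](O)[C@@H](CO[Si](c1ccccc1)(c1ccccc1)C(C)(C)C)[C@@H](CO)C(O[Si](CC)(CC)CC)c1ccc(O[Si](C)(C)C(C)(C)C)cc1
F7 | step 10 | (1S,2R,3S,4RS)-3-(acetoxymethyl)-4-{4-[(tert-butyldimethylsilyl)oxy]phenyl}-2-{[(tert-butyldiphenylsilyl)oxy]methyl}-1-(4-methoxyphenyl)-4-[(triethylsilyl)oxy]butyl acetate | COc1ccc(cc1)[C@@H](OC(C)=O)[C@@H](CO[Si](c1ccccc1)(c1ccccc1)C(C)(C)C)[C@@H](COC(C)=O)C(O[Si](CC)(CC)CC)c1ccc(O[Si](C)(C)C(C)(C)C)cc1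
F8 | step 10 | (1S,2R,3S,4RS)-3-(acetoxymethyl)-4-hydroxy-2-(hydroxymethyl)-4-(4-hydroxyphenyl)-1-(4-methoxyphenyl)butyl acetate | COc1ccc(cc1)[C@@H](OC(C)=O)[C@@H](CO)[C@@H](COC(C)=O)C(O)c1ccc(O)cc1
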